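Readings and results were computed for substances that don't exist; scatter was added.

Charged with 10 mM of E instead of 1.2 mM, the gamma flask held 58.2% of X at 90.0 s where the beta flask held 3.4%, and yet gamma's D and X together stood 41.6% short of the L charged.

| setting | beta | gamma | Friday's | Wednesday's | Monday's |
|---|---|---|---|---|---|
| L | 2 mM | 2 mM | 2.0 mM | 2.0 mM | 2.0 mM |
| E | 1.2 mM | 10 mM | 1.00 mM | 4.00 mM | 8.00 mM |
| remark | run made earlier | run made earlier |  |  |  |
| time |  |  | 3.0 min | 3.0 min | 3.0 min |

| run | time / s | D / % | X / % |
|---|---|---|---|
| beta | 25.0 | 16.1 | 2.2 |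
| beta | 50.0 | 10.1 | 3.2 |
| beta | 60.0 | 7.6 | 2.9 |
| beta | 90.0 | 3.8 | 3.4 |
| gamma | 25.0 | 11.6 | 51.2 |
| gamma | 50.0 | 0.7 | 57.8 |
| gamma | 60.0 | 0.5 | 57.6 |
| gamma | 90.0 | 0.2 | 58.2 |

(scatter of a reading: 0.3 percentage points)



1. which of these holds the largest part of the L at the end of Friday's (D / L / X)
2. which of these holds the largest part of the L at the end of Wednesday's (D / L / X)
3. which of these holds the largest part of the L at the end of Monday's (D / L / X)
4. final D in Wednesday's, as a percentage of the L charged

I opened the ledger with beta. Between 60.0 s and 90.0 s its D lost 3.8 percentage points while its X gained 0.5 points, so I gave D a second exit, into something unseen. In gamma I booked one E for each L reaching D and a second for each D reaching X, which left 6.84 mM of E at the close. I took it that L had not stayed beside so much E, and entered the shortfall as D gone by the exit.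

Dividing the rate of D to X by the rate of D through the exit removes time, and the ratio is cE over a constant that I call the even-split cE. Gamma's mean cE of 8.42 mM and its split gave 6.05 mM for the even-split cE, the cE at which D leaves equally by both ways.

The same ledger, with mean cE lowered by what each L takes, put 30.8% of the L as X in Wednesday's and 51.7% in Monday's. My ledger still closed Wednesday's with 1.38 mM of E, so I took L as the limiting reagent there. Its mean cE of 2.69 mM times 3.0 min exceeds gamma's product up to 50.0 s, so I wrote off its L, and Monday's too. Friday's E leaves at least half of its L. I committed to L, X, X, and to 0.475% of D in Wednesday's, halving beta's last reading every 30.0 s.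

The forecast said L, L, L and 0.8% of D, holding that “The final state is therefore L plus X”.

The flasks gave L in Friday's at 52.8%, X in Wednesday's at 28.3%, X in Monday's at 51.3%, and 0.121% of D in Wednesday's.

    L + E → J + D (k = 22.0 M⁻¹ s⁻¹)
    D + E → J + X (k = 8.80 M⁻¹ s⁻¹)
    D → G (k = 0.0490 s⁻¹)

In Wednesday's D had a half-life of 0.24 min by the step to G against 0.33 min by the step with E as charged, and at 0.156 min it went to G 1.9 times as fast as to X. Wednesday's closed with G over X at 2.53, where the even-split cE over my mean cE for that flask reads 2.25.

The neighbour charged with 1.0 mM of E has a mean cE of 0.500 mM if its E is used up, so by my reckoning the even-split cE sends 7.64% of its D to X, which is 3.55% of the L charged. At 3.00 min it held 2.40% of X, 52.8% of L and 0.73% of its E.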